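The numbers in the tables are simulated with constants of no real substance; scatter was added.

At the last alpha reading 19.5% of the starting material is left over, yet target had been climbing steadily at 10.1 mM h⁻¹, and that steady pace starts the quarrel about oak.

| flask | starting material | gas | free catalyst | temperature | remark | time |
|---|---|---|---|---|---|---|
| beta | 0.25 M | 22 mM (held) | 20 mM | 48 °C | run made earlier |  |
| alpha | 0.25 M | 22 mM (held) | 95 mM | 64 °C | run made earlier |  |
| ash | 0.25 M | 22 mM (held) | 60 mM |  | at 40 °C throughout | 10 h |
| oak | 0.25 M | 22 mM (held) | 14 mM |  | at 70 °C until 10 h, from then on at 40 °C | 20 h |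

| run | time / h | target / % | starting material / % |
|---|---|---|---|
| beta | 8.00 | 0 | 92.5 |
| beta | 15.0 | 1.6 | 90.6 |
| beta | 25.0 | 5.5 | 87.9 |
| beta | 30.0 | 7.7 | 85.8 |
| beta | 40.0 | 9.3 | 83.7 |
| alpha | 1.00 | 0.4 | 74.6 |
| alpha | 2.00 | 1.1 | 68.1 |
| alpha | 3.00 | 5.0 | 62.0 |
| alpha | 5.00 | 13.1 | 54.9 |
| alpha | 8.00 | 24.5 | 43.6 |
| alpha | 15.0 | 53.4 | 19.5 |

(readings scatter by 0.5 percentage points)

- which of the two ends with the higher amount of target, in percent of the starting material charged ("neither" if they lie within 2 percentage points) (ash / oak / neither)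
- target at the end, in percent of the starting material charged, ash
- target at the end, in percent of the starting material charged, oak

- at the start none of coupling partner is dissolved
- on the list of suspects stand: starting material + free catalyst -> catalyst intermediate A; catalyst intermediate A -> catalyst intermediate B; coupling partner + catalyst intermediate B -> catalyst intermediate C; catalyst intermediate C <-> by-product + catalyst intermediate D; catalyst intermediate D -> free catalyst + target; gas <-> coupling partner

Two chemists stand at the board. Both extend the straight stretch of target back to zero and read a lag: 9.81 h in beta, 1.75 h in alpha. Both also read a rate per catalyst charged: 0.0385 h⁻¹ in beta, 0.106 h⁻¹ in alpha.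

The first chemist treats these two rates as one temperature law and extends it to 70 °C, which gives 0.155 h⁻¹, so oak's 14 mM would make 2.17 mM h⁻¹.

The second chemist, whose reckoning I take as mine, objects. From beta to alpha the lag shrank by a factor 5.61, more than the factor 2.75 gained by the rate. So she reads alpha's pace as a ceiling, with the gas crossing to coupling partner as its rate-limiting step. She scales beta's rate by the lag's temperature law instead, a factor 10.7, and gets 0.412 h⁻¹ at 70 °C. Oak then asks for 5.77 mM h⁻¹, less than the ceiling. Over 10 h, less a lag of 0.917 h, that gives 3.74 turnovers, the hot-stage turnover count, c(target)/c(free catalyst). Oak should therefore reach 21.0%. At 40 °C her lag is 23.2 h, longer than ash's 10 h, so ash ends inside its lag, and she counts oak's cool stage as nothing.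

The forecast says oak, with ash at 0.4% and oak at 8.5% (4.5% to 13%), on the grounds that “14 mM gives about 2 mM/h, or 0.85 %/h, for 9 h”.

The flasks give 0.0670% in ash and 19.2% in oak, so oak ends higher.

    starting material + free catalyst → catalyst intermediate A (k = 8.10 M⁻¹ h⁻¹, Ea = 72.0 kJ mol⁻¹)
    catalyst intermediate A → catalyst intermediate B (k = 2.10 h⁻¹, Ea = 113 kJ mol⁻¹)
    coupling partner + catalyst intermediate B → catalyst intermediate C (k = 110 M⁻¹ h⁻¹, Ea = 54.0 kJ mol⁻¹)
    catalyst intermediate C ⇌ by-product + catalyst intermediate D (K = 0.290 M, k = 3.30 h⁻¹, Ea = 111 kJ mol⁻¹, ΔH = 17.0 kJ mol⁻¹)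
    catalyst intermediate D → free catalyst + target (k = 2.20 h⁻¹, Ea = 116 kJ mol⁻¹)
    gas ⇌ coupling partner, rate k6*(csat - [coupling partner]) (kL = 0.550 h⁻¹)
    (constants at 70 °C)

Oak's 19.2% is 3.42 turnovers against the reckoned 3.74. A neighbour flask, oak with 0.0056 M of free catalyst, reckons by the same count to 8.38% and stands at 8.67%. The first view's 0.106 h⁻¹ stands as a reading of alpha, with its 95 mM of free catalyst, a flask where the demand reckoned the second way, 20.5 mM h⁻¹, lay above the ceiling. Oak's hot stage averaged 4.66 mM h⁻¹, less than the crossing's top rate of 12.1 mM h⁻¹. At 10.0 h c(coupling partner) stood at 0.0123 M, so the crossing was delivering 5.32 mM h⁻¹.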